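## Retrosynthetic overview

1. The strategy rests on the 1,5-diene C10=C1–C2–C3–C4=C5 inside the ten-membered carbocycle (ring C1–C10), with C10 carrying the one-carbon unit C14. Cleaving C2–C3 and joining C5–C10 folds this ring back to a cis-1,2-dialkenylcyclohexanol (six-membered ring C5–C10).
2. Target ⇐ oxidative lactonisation O6/C12 (γ-lactone last), esters at O8 and O9, C14 by carbonylation of the C10 enol triflate ⇐ ten-membered C10 ketone.
3. Ten-membered ketone ⇐ anionic oxy-Cope ring expansion (forms C2–C3, breaks C5–C10).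
4. Cyclohexanol ⇐ CrCl2-mediated intramolecular allylation of a C10 vinyl ketone (forms C5–C10) ⇐ acyclic chain from a D-glucose-derived hex-5-enal (C7–C10, C1, C2; C8 and C9 are glucose C2 and C3) by Wittig reaction (C5, C6), cuprate addition (C7–C11) and enolate hydroxylation (O6); both C(=CH2)CH2O units come from 2-bromoprop-2-en-1-ol.
5. Ring order: six-membered carbocycle (step 18), ten-membered carbocycle (step 19), γ-lactone (step 30).

Key step: step 19

Remark: germacrane numbering is used throughout (C14 on C10, C15 on C4, C11–C13 on C7); DMB = 3,4-dimethoxybenzyl, PMB = 4-methoxybenzyl, TES = triethylsilyl, TBS = tert-butyldimethylsilyl, TBDPS = tert-butyldiphenylsilyl; 21 and 22 are assumed to be C5-epimer mixtures and 23–26 mixtures of C4=C5 isomers, all of which converge on one allylchromium species in step 18.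

## Route

Step 1
Reactants: 1 methyl 4,6-O-benzylidene-α-D-glucopyranoside
Product: 2 2-O-DMB ether of 1
Conditions: 3,4-dimethoxybenzyl chloride, n-Bu4NHSO4, 5% aq NaOH, CH2Cl2, reflux
Reagents that add atoms: 3,4-dimethoxybenzyl chloride, COc1ccc(CCl)cc1OC
Why: Phase-transfer Williamson etherification should go mainly to O2, the more acidic hydroxyl next to the anomeric acetal; no stereocentre is touched and O2 becomes O8 of the target.

Step 2
Reactants: 2 2-O-DMB ether
Product: 3 2-O-DMB-3-O-PMB glucoside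
Conditions: NaH, 4-methoxybenzyl chloride, n-Bu4NI, DMF, 0 °C to rt
Reagents that add atoms: 4-methoxybenzyl chloride, COc1ccc(CCl)cc1
Why: Williamson etherification of the only free hydroxyl (O3, later O9) gives two benzyl-type ethers that DDQ can later remove one after the other.

Step 3
Reactants: 3 2-O-DMB-3-O-PMB glucoside
Product: 4 4,6-diol
Conditions: 80% aq AcOH, 45 °C
Reagents that add atoms: none
Why: Mild acid hydrolysis cleaves the benzylidene acetal while the methyl glycoside and both benzyl-type ethers should survive dilute acetic acid.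

Step 4
Reactants: 4 4,6-diol
Product: 5 6-deoxy-6-iodo glucoside
Conditions: I2, PPh3, imidazole, toluene, 70 °C
Reagents that add atoms: iodine, II
Why: Appel-type iodination through the alkoxyphosphonium salt is selective for the primary C6 hydroxyl over the hindered secondary O4–H.

Step 5
Reactants: 5 6-deoxy-6-iodo glucoside
Product: 6 4-O-TES 6-iodo glucoside
Conditions: Et3SiOTf, 2,6-lutidine, CH2Cl2, −78 to 0 °C
Reagents that add atoms: triethylsilyl trifluoromethanesulfonate, CC[Si](CC)(CC)OS(=O)(=O)C(F)(F)F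
Why: Silylation masks O4 (later the C10 oxygen) so that the γ-hydroxy aldehyde freed in step 6 cannot close to a lactol or add to the enoate of step 7.

Step 6
Reactants: 6 4-O-TES 6-iodo glucoside
Product: 7 hex-5-enal (C7 aldehyde with 8-ODMB, 9-OPMB, 10-OTES and the C1=C2 vinyl group)
Conditions: Zn dust (activated), THF/H2O 9:1, sonication, 40 °C
Reagents that add atoms: none
Why: Zinc-mediated reductive fragmentation of the 6-iodo glycoside (Vasella fragmentation) expels the ring oxygen to give the C5=C6 alkene and the C1 aldehyde under neutral conditions, keeping the C2, C3 and C4 configurations.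

Step 7
Reactants: 7 hex-5-enal
Product: 8 (E)-enoate
Conditions: Ph3P=CHCO2Et, CH2Cl2, rt
Reagents that add atoms: ethyl (triphenylphosphoranylidene)acetate, CCOC(=O)C=P(c1ccccc1)(c1ccccc1)c1ccccc1
Why: Wittig olefination with the stabilised ylide in an aprotic solvent should give the (E)-C6=C7 enoate without epimerising the α-alkoxy aldehyde.

Step 8
Reactants: 9 2-bromoprop-2-en-1-ol
Product: 10 2-bromoallyl TBS ether
Conditions: t-BuMe2SiCl, imidazole, CH2Cl2, 0 °C to rt
Reagents that add atoms: tert-butyldimethylsilyl chloride, CC(C)(C)[Si](C)(C)Cl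
Why: Standard silylation of the primary allylic alcohol gives the precursor of the C11–C13 alkenyl nucleophile.

Step 9
Reactants: 8 (E)-enoate; 10 2-bromoallyl TBS ether
Product: 14 ethyl ester carrying the C7 alkenyl group, via alkenyllithium 11 (not isolated), via lithium dialkenylcuprate 12 (not isolated), via silyl ketene acetal 13 (not isolated)
Conditions: 10, t-BuLi (2 equiv), Et2O, −78 °C; CuI (0.5 equiv), −40 °C; then Me3SiCl and 8, THF, −78 to −40 °C; aq NH4Cl/NH3
Reagents that add atoms: none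
Why: Me3SiCl-accelerated conjugate addition of the alkenyl cuprate to the γ-alkoxy (E)-enoate should form C7–C11 anti to the C8–O bond (1,2-induction of the modified Felkin–Anh type), which is the 7,8-relationship of the target.

Step 10
Reactants: 14 ethyl ester
Product: 16 α-hydroxy ester, via potassium enolate 15 (not isolated)
Conditions: KN(SiMe3)2, THF, −78 °C; 2-(phenylsulfonyl)-3-phenyloxaziridine, −78 °C; aq NH4Cl
Reagents that add atoms: 2-(phenylsulfonyl)-3-phenyloxaziridine, O=S(=O)(c1ccccc1)N1OC1c1ccccc1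
Why: Electrophilic hydroxylation of the ester enolate with the N-sulfonyloxaziridine should occur with H7 eclipsing the enolate plane (allylic 1,3-strain) and on the face away from the larger C8 alkoxyalkyl chain, which sets O6 syn to the C7 alkenyl group.

Step 11
Reactants: 16 α-hydroxy ester
Product: 17 α-silyloxy ester
Conditions: t-BuMe2SiOTf, 2,6-lutidine, CH2Cl2, −78 to 0 °C
Reagents that add atoms: tert-butyldimethylsilyl trifluoromethanesulfonate, CC(C)(C)[Si](C)(C)OS(=O)(=O)C(F)(F)F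
Why: Silylation protects O6 with a group that is later removed together with the O12 silyl ether just before lactonisation.

Step 12
Reactants: 17 α-silyloxy ester
Product: 18 C5 aldehyde
Conditions: i-Bu2AlH, CH2Cl2, −78 °C; aq potassium sodium tartrate
Reagents that add atoms: none
Why: Partial reduction of the α-alkoxy ester should stop at the aldehyde because the tetrahedral aluminium hemiacetal is stable at −78 °C.

Step 13
Reactants: 9 2-bromoprop-2-en-1-ol
Product: 19 2-bromoallyl TBDPS ether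
Conditions: t-BuPh2SiCl, imidazole, CH2Cl2, rt
Reagents that add atoms: tert-butyldiphenylsilyl chloride, CC(C)(C)[Si](Cl)(c1ccccc1)c1ccccc1
Why: Standard silylation gives the C3/C4/C15 unit with the acid-robust silyl group that has to survive to the last step.

Step 14
Reactants: 18 C5 aldehyde; 19 2-bromoallyl TBDPS ether
Product: 21 secondary allylic alcohol at C5, via alkenyllithium 20 (not isolated)
Conditions: 19, t-BuLi (2 equiv), Et2O, −78 °C; then 18, −78 °C; aq NH4Cl
Reagents that add atoms: none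
Why: Bromine–lithium exchange and 1,2-addition to the aldehyde attach C4 with C3 and C15; the C5 carbinol configuration is irrelevant because C5 becomes the γ-carbon of an allylmetal in step 18.

Step 15
Reactants: 21 secondary allylic alcohol
Product: 23 primary allylic bromide (C3–Br, C4=C5), via mesylate 22 (not isolated)
Conditions: MsCl, Et3N, CH2Cl2, −30 °C; then LiBr, THF, 0 °C to rt
Reagents that add atoms: lithium bromide, [Li+].[Br-]
Why: Mesylation followed by bromide displacement (SN2 and SN2′ with allylic transposition) should give the more substituted alkene, and every regio- and stereoisomer leads to the same allylchromium species.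

Step 16
Reactants: 23 allylic bromide TES ether
Product: 24 allylic bromide with free C10 hydroxyl
Conditions: PPTS, MeOH/CH2Cl2, 0 °C
Reagents that add atoms: none
Why: Acid-catalysed methanolysis removes the secondary triethylsilyl ether much faster than the tert-butylsilyl ethers, and the allylic bromide should tolerate the short cold exposure.

Step 17
Reactants: 24 allylic bromide alcohol
Product: 25 vinyl ketone allylic bromide
Conditions: Dess–Martin periodinane, NaHCO3, CH2Cl2, 0 °C to rt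
Reagents that add atoms: none
Why: Buffered Dess–Martin oxidation of the allylic alcohol gives the α-alkoxy vinyl ketone under neutral conditions, which erases the glucose C4 stereocentre without epimerising C9.

Step 18
Reactants: 25 vinyl ketone allylic bromide
Product: 27 cis-1,2-dialkenylcyclohexanol (oxy-Cope precursor), via allylchromium species 26 (not isolated)
Conditions: CrCl2 (6 equiv), THF, 0.005 M, rt
Reagents that add atoms: none
Why: Intramolecular Nozaki–Hiyama allylation, in which the allylchromium adds through C5 to the C10 ketone in a chair transition state trans-fused to the forming ring; H6 eclipses the allyl plane (allylic 1,3-strain) with the C6 silyloxy group anti to the new bond, which should place the C5 alkenyl group trans to O6 and to the C10 hydroxyl and therefore cis to the vinyl group.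

Step 19
Reactants: 27 cis-1,2-dialkenylcyclohexanol
Product: 30 ten-membered C10 ketone with ring-cis C4=C5, via potassium alkoxide 28 (not isolated), via potassium enolate 29 (not isolated)
Conditions: KH, 18-crown-6, THF, 0 °C to rt; aq NH4Cl at −78 °C
Reagents that add atoms: none
Why: KH with 18-crown-6 gives the free alkoxide 28, whose oxyanion weakens the C5–C10 bond so that the 1,5-diene C2=C1–C10–C5–C4=C3 undergoes a chair-like [3,3] shift to enolate 29, which is protonated at C1 on cold quench. The closest known reaction type is the anionic oxy-Cope ring expansion of 1,2-dialkenylcyclohexanols to cyclodec-5-enones. The ten-membered ring is closed by ring expansion and not end to end: the new C2–C3 σ bond joins the two alkenyl termini while the C5–C10 bond of the six-membered ring breaks, so all ten ring atoms are already held together. No stereocentre is created and C6–C9 are untouched; the two new double-bond geometries follow from the chair, in which C6 and the oxyanion are axial, giving the ring-cis C4=C5 bond and the enolate with O cis to C2. The step needs the cyclohexane chair with the C5 alkenyl group equatorial and the C10 vinyl group axial, and the equatorial C6 silyloxy and C7 alkenyl groups secure it because the other chair would carry three adjacent axial substituents. The cold quench keeps enolate 29 from equilibrating towards C9, which would epimerise C9 or expel the C8 alkoxide.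

Step 20
Reactants: 30 ten-membered ketone
Product: 32 enol triflate (C1=C10 ring-trans), via sodium enolate 31 (not isolated)
Conditions: NaN(SiMe3)2, THF, −78 °C; PhNTf2, −78 to −20 °C; aq NH4Cl
Reagents that add atoms: N-phenylbis(trifluoromethanesulfonimide), O=S(=O)(N(c1ccccc1)S(=O)(=O)C(F)(F)F)C(F)(F)F
Why: Kinetic deprotonation by the sodium amide should take the C1 methylene and not the hindered alkoxy-bearing C9 methine and give the sodium enolate with O cis to C2 (the branched C9 avoids C2), which PhNTf2 O-sulfonylates to the enol triflate (enolate triflation).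

Step 21
Reactants: 32 enol triflate
Product: 33 methyl ester at C14 (C1=C10 ring-trans)
Conditions: Pd(PPh3)4 (10 mol %), CO (1 atm), MeOH, Et3N, DMF, 60 °C
Reagents that add atoms: carbon monoxide, [C-]#[O+]; methanol, CO
Why: Palladium-catalysed alkoxycarbonylation (oxidative addition, CO insertion, methanolysis of the acylpalladium) attaches C14 to C10 with retention of the alkene geometry.

Step 22
Reactants: 33 methyl ester
Product: 34 C14 allylic alcohol
Conditions: i-Bu2AlH, CH2Cl2, −78 °C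
Reagents that add atoms: none
Why: 1,2-Reduction of the enoate, the only carbonyl group present, brings C14 to the alcohol level before any other ester is installed.

Step 23
Reactants: 34 C14 allylic alcohol
Product: 35 (Z)-enal (C1=C10 ring-trans)
Conditions: MnO2, CH2Cl2, rt
Reagents that add atoms: none
Why: MnO2 oxidises the only free (allylic) alcohol to the enal and leaves the ethers and the other alkenes alone.

Step 24
Reactants: 35 (Z)-enal
Product: 36 (E)-enal (C1=C10 ring-cis)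
Conditions: DABCO (0.2 equiv), CH2Cl2, rt
Reagents that add atoms: none
Why: Reversible conjugate addition of the amine to the enal allows rotation about C1–C10 and should return the thermodynamically preferred (E)-enal, with the formyl group trans to C2 and both ring alkenes ring-cis as in the target.

Step 25
Reactants: 36 (E)-enal
Product: 37 C8 alcohol
Conditions: DDQ (1.1 equiv), CH2Cl2/pH 7 buffer, 0 °C
Reagents that add atoms: none
Why: Oxidative cleavage of the benzyl-type ether by hydride abstraction; the more electron-rich DMB ether is oxidised faster than the PMB ether, so only O8 should be freed.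

Step 26
Reactants: 37 C8 alcohol; 38 (R)-2-methylbutanoic acid
Product: 39 C8 (R)-2-methylbutanoate
Conditions: DCC, DMAP, CH2Cl2, 0 °C to rt
Reagents that add atoms: none
Why: Steglich esterification acylates the hindered secondary hydroxyl under near-neutral conditions that should not racemise the α-stereocentre of the acid; that stereocentre comes from the chiral pool.

Step 27
Reactants: 39 C8 ester
Product: 40 C9 alcohol
Conditions: DDQ (2 equiv), CH2Cl2/pH 7 buffer, rt
Reagents that add atoms: none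
Why: A second, more forcing DDQ oxidation removes the PMB ether under neutral conditions that should not move the hindered O8 ester.

Step 28
Reactants: 40 C9 alcohol
Product: 41 C9 acetate
Conditions: Ac2O, pyridine, DMAP (cat.), CH2Cl2, 0 °C
Reagents that add atoms: acetic anhydride, CC(=O)OC(C)=O
Why: Fast acetylation caps O9 before the oxidation of step 30, in which a free allylic C9 hydroxyl could be oxidised or could compete for the C12 aldehyde.

Step 29
Reactants: 41 C9 acetate
Product: 42 6,12-diol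
Conditions: HF·pyridine, pyridine, THF, 0 °C to rt
Reagents that add atoms: none
Why: Buffered HF cleaves the two tert-butyldimethylsilyl ethers (O12 primary, O6 secondary) well before the primary tert-butyldiphenylsilyl ether at O15.

Step 30
Reactants: 42 6,12-diol
Product: 44 α-methylene-γ-lactone with 15-OTBDPS, via lactol 43 (not isolated)
Conditions: TEMPO (cat.), PhI(OAc)2, CH2Cl2, rt
Reagents that add atoms: none
Why: Oxoammonium oxidation is selective for the primary allylic C12 hydroxyl; the resulting 2-substituted acrolein is trapped by O6 as the five-membered lactol, which is oxidised on to the lactone (oxidative lactonisation of a 2-methylene-1,4-diol).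

Step 31
Reactants: 44 lactone silyl ether
Product: 45 target CNP0247637.4
Conditions: HF·pyridine, THF, rt
Reagents that add atoms: none
Why: Acidic fluoride removes the last silyl ether to free the C15 alcohol without touching the lactone, the two esters or the enal.

## Compound list

1 | methyl 4,6-O-benzylidene-α-D-glucopyranoside | CO[C@H]1O[C@@H]2CO[C@@H](c3ccccc3)O[C@H]2[C@H](O)[C@H]1O | starting material
2 | methyl 4,6-O-benzylidene-2-O-(3,4-dimethoxybenzyl)-α-D-glucopyranoside | CO[C@H]1O[C@@H]2CO[C@@H](c3ccccc3)O[C@H]2[C@H](O)[C@H]1OCc1ccc(OC)c(OC)c1 | intermediate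
3 | methyl 4,6-O-benzylidene-2-O-(3,4-dimethoxybenzyl)-3-O-(4-methoxybenzyl)-α-D-glucopyranoside | CO[C@H]1O[C@@H]2CO[C@@H](c3ccccc3)O[C@H]2[C@H](OCc2ccc(OC)cc2)[C@H]1OCc1ccc(OC)c(OC)c1 | intermediate
4 | methyl 2-O-(3,4-dimethoxybenzyl)-3-O-(4-methoxybenzyl)-α-D-glucopyranoside | CO[C@H]1O[C@H](CO)[C@@H](O)[C@H](OCc2ccc(OC)cc2)[C@H]1OCc1ccc(OC)c(OC)c1 | intermediate
5 | methyl 6-deoxy-6-iodo-2-O-DMB-3-O-PMB-α-D-glucopyranoside | CO[C@H]1O[C@H](CI)[C@@H](O)[C@H](OCc2ccc(OC)cc2)[C@H]1OCc1ccc(OC)c(OC)c1 | intermediate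
6 | methyl 6-deoxy-6-iodo-2-O-DMB-3-O-PMB-4-O-TES-α-D-glucopyranoside | CO[C@H]1O[C@H](CI)[C@@H](O[Si](CC)(CC)CC)[C@H](OCc2ccc(OC)cc2)[C@H]1OCc1ccc(OC)c(OC)c1 | intermediate
7 | 5,6-dideoxy-2-O-DMB-3-O-PMB-4-O-TES-D-xylo-hex-5-enose (open-chain aldehyde; C7 aldehyde, 8-ODMB, 9-OPMB, 10-OTES, C1=C2 vinyl) | O=C[C@H](OCc1ccc(OC)c(OC)c1)[C@@H](OCc1ccc(OC)cc1)[C@H](O[Si](CC)(CC)CC)C=C | intermediate
8 | ethyl (E)-enoate (C5 ester, C6=C7, 8-ODMB, 9-OPMB, 10-OTES, C1=C2 vinyl; glucose C2–C4 configurations) | CCOC(=O)/C=C/[C@H](OCc1ccc(OC)c(OC)c1)[C@@H](OCc1ccc(OC)cc1)[C@H](O[Si](CC)(CC)CC)C=C | intermediate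
9 | 2-bromoprop-2-en-1-ol | OCC(Br)=C | starting material
10 | [(2-bromoprop-2-en-1-yl)oxy](tert-butyl)dimethylsilane | C=C(Br)CO[Si](C)(C)C(C)(C)C | intermediate
11 | [3-(tert-butyldimethylsilyloxy)prop-1-en-2-yl]lithium | [Li]C(=C)CO[Si](C)(C)C(C)(C)C | intermediate
12 | lithium bis[3-(tert-butyldimethylsilyloxy)prop-1-en-2-yl]cuprate | [Li+].C=C(CO[Si](C)(C)C(C)(C)C)[Cu-]C(=C)CO[Si](C)(C)C(C)(C)C | intermediate
13 | trimethylsilyl ketene acetal of 14 (ketene acetal geometry not defined) | CCOC(O[Si](C)(C)C)=C[C@H](C(=C)CO[Si](C)(C)C(C)(C)C)[C@H](OCc1ccc(OC)c(OC)c1)[C@@H](OCc1ccc(OC)cc1)[C@H](O[Si](CC)(CC)CC)C=C | intermediate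
14 | ethyl ester with C7 bearing C(=CH2)CH2OTBS, 7,8-anti (C6 methylene; 8-ODMB, 9-OPMB, 10-OTES, vinyl) | CCOC(=O)C[C@H](C(=C)CO[Si](C)(C)C(C)(C)C)[C@H](OCc1ccc(OC)c(OC)c1)[C@@H](OCc1ccc(OC)cc1)[C@H](O[Si](CC)(CC)CC)C=C | intermediate
15 | potassium enolate of 14 (geometry not defined) | CCOC([O-])=C[C@H](C(=C)CO[Si](C)(C)C(C)(C)C)[C@H](OCc1ccc(OC)c(OC)c1)[C@@H](OCc1ccc(OC)cc1)[C@H](O[Si](CC)(CC)CC)C=C.[K+] | intermediate
16 | ethyl 6-hydroxy ester, 6,7-syn and 7,8-anti | CCOC(=O)[C@@H](O)[C@H](C(=C)CO[Si](C)(C)C(C)(C)C)[C@H](OCc1ccc(OC)c(OC)c1)[C@@H](OCc1ccc(OC)cc1)[C@H](O[Si](CC)(CC)CC)C=C | intermediate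
17 | ethyl 6-OTBS ester | CCOC(=O)[C@@H](O[Si](C)(C)C(C)(C)C)[C@H](C(=C)CO[Si](C)(C)C(C)(C)C)[C@H](OCc1ccc(OC)c(OC)c1)[C@@H](OCc1ccc(OC)cc1)[C@H](O[Si](CC)(CC)CC)C=C | intermediate
18 | C5 aldehyde (6-OTBS, C7 alkenyl, 8-ODMB, 9-OPMB, 10-OTES, vinyl) | O=C[C@@H](O[Si](C)(C)C(C)(C)C)[C@H](C(=C)CO[Si](C)(C)C(C)(C)C)[C@H](OCc1ccc(OC)c(OC)c1)[C@@H](OCc1ccc(OC)cc1)[C@H](O[Si](CC)(CC)CC)C=C | intermediate
19 | [(2-bromoprop-2-en-1-yl)oxy](tert-butyl)diphenylsilane | C=C(Br)CO[Si](c1ccccc1)(c1ccccc1)C(C)(C)C | intermediate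
20 | [3-(tert-butyldiphenylsilyloxy)prop-1-en-2-yl]lithium | [Li]C(=C)CO[Si](c1ccccc1)(c1ccccc1)C(C)(C)C | intermediate
21 | C5 secondary allylic alcohol bearing C4(=C3H2)C15H2OTBDPS (mixture of C5 epimers) | C=C(CO[Si](c1ccccc1)(c1ccccc1)C(C)(C)C)C(O)[C@@H](O[Si](C)(C)C(C)(C)C)[C@H](C(=C)CO[Si](C)(C)C(C)(C)C)[C@H](OCc1ccc(OC)c(OC)c1)[C@@H](OCc1ccc(OC)cc1)[C@H](O[Si](CC)(CC)CC)C=C | intermediate
22 | C5 mesylate of 21 (mixture of C5 epimers) | C=C(CO[Si](c1ccccc1)(c1ccccc1)C(C)(C)C)C(OS(C)(=O)=O)[C@@H](O[Si](C)(C)C(C)(C)C)[C@H](C(=C)CO[Si](C)(C)C(C)(C)C)[C@H](OCc1ccc(OC)c(OC)c1)[C@@H](OCc1ccc(OC)cc1)[C@H](O[Si](CC)(CC)CC)C=C | intermediate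
23 | primary allylic bromide (C3–Br, C4=C5 as E/Z mixture), 10-OTES | BrCC(CO[Si](c1ccccc1)(c1ccccc1)C(C)(C)C)=C[C@@H](O[Si](C)(C)C(C)(C)C)[C@H](C(=C)CO[Si](C)(C)C(C)(C)C)[C@H](OCc1ccc(OC)c(OC)c1)[C@@H](OCc1ccc(OC)cc1)[C@H](O[Si](CC)(CC)CC)C=C | intermediate
24 | allylic bromide with free C10 hydroxyl | BrCC(CO[Si](c1ccccc1)(c1ccccc1)C(C)(C)C)=C[C@@H](O[Si](C)(C)C(C)(C)C)[C@H](C(=C)CO[Si](C)(C)C(C)(C)C)[C@H](OCc1ccc(OC)c(OC)c1)[C@@H](OCc1ccc(OC)cc1)[C@H](O)C=C | intermediate
25 | C10 vinyl ketone with the allylic bromide | BrCC(CO[Si](c1ccccc1)(c1ccccc1)C(C)(C)C)=C[C@@H](O[Si](C)(C)C(C)(C)C)[C@H](C(=C)CO[Si](C)(C)C(C)(C)C)[C@H](OCc1ccc(OC)c(OC)c1)[C@@H](OCc1ccc(OC)cc1)C(=O)C=C | intermediate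
26 | allylchromium dichloride derived from 25 | Cl[Cr](Cl)CC(CO[Si](c1ccccc1)(c1ccccc1)C(C)(C)C)=C[C@@H](O[Si](C)(C)C(C)(C)C)[C@H](C(=C)CO[Si](C)(C)C(C)(C)C)[C@H](OCc1ccc(OC)c(OC)c1)[C@@H](OCc1ccc(OC)cc1)C(=O)C=C | intermediate
27 | cis-1,2-dialkenylcyclohexanol (ring C5–C10): C10 tertiary alcohol with vinyl; C5 C(=CH2)CH2OTBDPS cis to the vinyl group; 6-OTBS; C7 C(=CH2)CH2OTBS; 8-ODMB; 9-OPMB | C=C[C@@]1(O)[C@H](OCc2ccc(OC)cc2)[C@@H](OCc2ccc(OC)c(OC)c2)[C@@H](C(=C)CO[Si](C)(C)C(C)(C)C)[C@H](O[Si](C)(C)C(C)(C)C)[C@H]1C(=C)CO[Si](c2ccccc2)(c2ccccc2)C(C)(C)C | intermediate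
28 | potassium alkoxide of 27 | C=C[C@@]1([O-])[C@H](OCc2ccc(OC)cc2)[C@@H](OCc2ccc(OC)c(OC)c2)[C@@H](C(=C)CO[Si](C)(C)C(C)(C)C)[C@H](O[Si](C)(C)C(C)(C)C)[C@H]1C(=C)CO[Si](c2ccccc2)(c2ccccc2)C(C)(C)C.[K+] | intermediate
29 | potassium enolate of 30 (C1=C10, O cis to C2; C4=C5 ring-cis) | CC(C)(C)[Si](C)(C)O[C@@H]1/C=C(/CO[Si](c2ccccc2)(c2ccccc2)C(C)(C)C)CC/C=C(\[O-])[C@H](OCc2ccc(OC)cc2)[C@@H](OCc2ccc(OC)c(OC)c2)[C@H]1C(=C)CO[Si](C)(C)C(C)(C)C.[K+] | intermediate
30 | ten-membered C10 ketone: ring-cis C4=C5 with C15H2OTBDPS, 6-OTBS, C7 C(=CH2)CH2OTBS, 8-ODMB, 9-OPMB | CC(C)(C)[Si](C)(C)O[C@@H]1/C=C(/CO[Si](c2ccccc2)(c2ccccc2)C(C)(C)C)CCCC(=O)[C@H](OCc2ccc(OC)cc2)[C@@H](OCc2ccc(OC)c(OC)c2)[C@H]1C(=C)CO[Si](C)(C)C(C)(C)C | intermediate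
31 | sodium enolate of 30 (C1=C10, O cis to C2; C4=C5 ring-cis) | CC(C)(C)[Si](C)(C)O[C@@H]1/C=C(/CO[Si](c2ccccc2)(c2ccccc2)C(C)(C)C)CC/C=C(\[O-])[C@H](OCc2ccc(OC)cc2)[C@@H](OCc2ccc(OC)c(OC)c2)[C@H]1C(=C)CO[Si](C)(C)C(C)(C)C.[Na+] | intermediate
32 | C10 enol triflate (C1=C10 ring-trans, OTf cis to C2) | CC(C)(C)[Si](C)(C)O[C@@H]1/C=C(/CO[Si](c2ccccc2)(c2ccccc2)C(C)(C)C)CC/C=C(\OS(=O)(=O)C(F)(F)F)[C@H](OCc2ccc(OC)cc2)[C@@H](OCc2ccc(OC)c(OC)c2)[C@H]1C(=C)CO[Si](C)(C)C(C)(C)C | intermediate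
33 | C14 methyl ester (C1=C10 ring-trans) | CC(C)(C)[Si](C)(C)O[C@@H]1/C=C(/CO[Si](c2ccccc2)(c2ccccc2)C(C)(C)C)CC/C=C(\C(=O)OC)[C@H](OCc2ccc(OC)cc2)[C@@H](OCc2ccc(OC)c(OC)c2)[C@H]1C(=C)CO[Si](C)(C)C(C)(C)C | intermediate
34 | C14 allylic alcohol (C1=C10 ring-trans) | CC(C)(C)[Si](C)(C)O[C@@H]1/C=C(/CO[Si](c2ccccc2)(c2ccccc2)C(C)(C)C)CC/C=C(\CO)[C@H](OCc2ccc(OC)cc2)[C@@H](OCc2ccc(OC)c(OC)c2)[C@H]1C(=C)CO[Si](C)(C)C(C)(C)C | intermediate
35 | C14 (Z)-enal (C1=C10 ring-trans) | CC(C)(C)[Si](C)(C)O[C@@H]1/C=C(/CO[Si](c2ccccc2)(c2ccccc2)C(C)(C)C)CC/C=C(\C=O)[C@H](OCc2ccc(OC)cc2)[C@@H](OCc2ccc(OC)c(OC)c2)[C@H]1C(=C)CO[Si](C)(C)C(C)(C)C | intermediate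
36 | C14 (E)-enal (C1=C10 and C4=C5 both ring-cis) | CC(C)(C)[Si](C)(C)O[C@@H]1/C=C(/CO[Si](c2ccccc2)(c2ccccc2)C(C)(C)C)CC/C=C(/C=O)[C@H](OCc2ccc(OC)cc2)[C@@H](OCc2ccc(OC)c(OC)c2)[C@H]1C(=C)CO[Si](C)(C)C(C)(C)C | intermediate
37 | C8 alcohol (9-OPMB kept) | CC(C)(C)[Si](C)(C)O[C@@H]1/C=C(/CO[Si](c2ccccc2)(c2ccccc2)C(C)(C)C)CC/C=C(/C=O)[C@H](OCc2ccc(OC)cc2)[C@@H](O)[C@H]1C(=C)CO[Si](C)(C)C(C)(C)C | intermediate
38 | (R)-2-methylbutanoic acid | CC[C@@H](C)C(=O)O | starting material
39 | C8 (R)-2-methylbutanoate with 9-OPMB | CC(C)(C)[Si](C)(C)O[C@@H]1/C=C(/CO[Si](c2ccccc2)(c2ccccc2)C(C)(C)C)CC/C=C(/C=O)[C@H](OCc2ccc(OC)cc2)[C@@H](OC(=O)[C@H](C)CC)[C@H]1C(=C)CO[Si](C)(C)C(C)(C)C | intermediate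
40 | C9 alcohol with the C8 ester | CC(C)(C)[Si](C)(C)O[C@@H]1/C=C(/CO[Si](c2ccccc2)(c2ccccc2)C(C)(C)C)CC/C=C(/C=O)[C@H](O)[C@@H](OC(=O)[C@H](C)CC)[C@H]1C(=C)CO[Si](C)(C)C(C)(C)C | intermediate
41 | C9 acetate with the C8 ester | CC(C)(C)[Si](C)(C)O[C@@H]1/C=C(/CO[Si](c2ccccc2)(c2ccccc2)C(C)(C)C)CC/C=C(/C=O)[C@H](OC(C)=O)[C@@H](OC(=O)[C@H](C)CC)[C@H]1C(=C)CO[Si](C)(C)C(C)(C)C | intermediate
42 | 6,12-diol (15-OTBDPS kept) | O[C@@H]1/C=C(/CO[Si](c2ccccc2)(c2ccccc2)C(C)(C)C)CC/C=C(/C=O)[C@H](OC(C)=O)[C@@H](OC(=O)[C@H](C)CC)[C@H]1C(=C)CO | intermediate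
43 | C12 lactol bridged to O6 (mixture of anomers) | C=C1C(O)O[C@@H]2/C=C(/CO[Si](c3ccccc3)(c3ccccc3)C(C)(C)C)CC/C=C(/C=O)[C@H](OC(C)=O)[C@@H](OC(=O)[C@H](C)CC)[C@@H]12 | intermediate
44 | 15-O-TBDPS ether of the target | C=C1C(=O)O[C@@H]2/C=C(/CO[Si](c3ccccc3)(c3ccccc3)C(C)(C)C)CC/C=C(/C=O)[C@H](OC(C)=O)[C@@H](OC(=O)[C@H](C)CC)[C@@H]12 | intermediate
45 | CNP0247637.4 (9-acetoxy-8-[(R)-2-methylbutanoyloxy]-15-hydroxy-14-oxogermacra-1(10),4,11(13)-trien-12,6-olide, both ring alkenes ring-cis) | C=C1C(=O)O[C@@H]2/C=C(/CO)CC/C=C(/C=O)[C@H](OC(C)=O)[C@@H](OC(=O)[C@H](C)CC)[C@@H]12 | target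

## Step count and risks

Total step count: 31. Longest linear sequence: 29 steps (steps 1–7, 9–12 and 14–31, from compound 1); steps 8 and 13 make the two alkenyl bromides.

Steps most likely to fail:

Step 19 (oxy-Cope ring expansion). The alkoxide may react through a boat or through the other chair and give the wrong C4=C5 geometry. The enolate may also equilibrate towards C9 before the quench, with epimerisation or loss of the C8 alkoxide. Fallback: a neutral siloxy-Cope rearrangement that avoids any free alkoxide or enolate. It sets out from 27. Silylation of the tertiary hydroxyl (Me3SiOTf, 2,6-lutidine, CH2Cl2, −78 °C) gives the trimethylsilyl ether F1. Thermolysis in degassed o-dichlorobenzene in base-washed glass at 180–200 °C should bring about the [3,3] shift to the trimethylsilyl enol ether F2. Dilute AcOH in THF/H2O at 0 °C hydrolyses F2 and the sequence comes back to the route at 30.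

Step 18 (chromium-mediated ring closure). The excess CrCl2 may reduce the α-alkoxy vinyl ketone, or the labile allylic bromide may be lost before the C5–C10 bond forms. Ring closure through a cis-fused transition state would also erode control at C10. Fallback: palladium-catalysed umpolung of an allylic acetate in place of the bromide and the stoichiometric reductant. It sets out from 21. Acetylation (Ac2O, pyridine, DMAP) gives the allylic acetate F3. PPTS in MeOH/CH2Cl2 at 0 °C removes the triethylsilyl group to give the C10 alcohol F4. Dess–Martin oxidation gives the vinyl ketone F5. Pd(PPh3)4 (catalytic) with InI in THF converts the allylic acetate through a π-allylpalladium complex into an allylindium species, which should add through C5 to the ketone in the same chair arrangement. The sequence comes back to the route at 27.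

Step 10 (enolate hydroxylation). Facial selectivity may be poor, because the two groups on C7 (the alkenyl group and the alkoxyalkyl chain) differ less in size than in the usual methyl-bearing cases. Fallback: oxygenation followed by inversion. It sets out from 14, whose hydroxylation under the same conditions would then deliver the C6 epimer F6. A Mitsunobu reaction (4-nitrobenzoic acid, PPh3, diisopropyl azodicarboxylate, THF, 0 °C) inverts C6 and gives the 4-nitrobenzoate F7. K2CO3 in ethanol at 0 °C cleaves the aryl ester without changing the ethyl ester, and the sequence comes back to the route at 16.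

## Further compounds

F1 | step 19 | trimethylsilyl ether of 27 | C=C[C@@]1(O[Si](C)(C)C)[C@H](OCc2ccc(OC)cc2)[C@@H](OCc2ccc(OC)c(OC)c2)[C@@H](C(=C)CO[Si](C)(C)C(C)(C)C)[C@H](O[Si](C)(C)C(C)(C)C)[C@H]1C(=C)CO[Si](c2ccccc2)(c2ccccc2)C(C)(C)C
F2 | step 19 | trimethylsilyl enol ether of 30 (C1=C10, O cis to C2) | CC(C)(C)[Si](C)(C)O[C@@H]1/C=C(/CO[Si](c2ccccc2)(c2ccccc2)C(C)(C)C)CC/C=C(\O[Si](C)(C)C)[C@H](OCc2ccc(OC)cc2)[C@@H](OCc2ccc(OC)c(OC)c2)[C@H]1C(=C)CO[Si](C)(C)C(C)(C)C
F3 | step 18 | C5 acetate of 21 (mixture of C5 epimers) | C=C(CO[Si](c1ccccc1)(c1ccccc1)C(C)(C)C)C(OC(C)=O)[C@@H](O[Si](C)(C)C(C)(C)C)[C@H](C(=C)CO[Si](C)(C)C(C)(C)C)[C@H](OCc1ccc(OC)c(OC)c1)[C@@H](OCc1ccc(OC)cc1)[C@H](O[Si](CC)(CC)CC)C=C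
F4 | step 18 | C5 acetate with free C10 hydroxyl | C=C(CO[Si](c1ccccc1)(c1ccccc1)C(C)(C)C)C(OC(C)=O)[C@@H](O[Si](C)(C)C(C)(C)C)[C@H](C(=C)CO[Si](C)(C)C(C)(C)C)[C@H](OCc1ccc(OC)c(OC)c1)[C@@H](OCc1ccc(OC)cc1)[C@H](O)C=C
F5 | step 18 | C5 acetate with the C10 vinyl ketone | C=C(CO[Si](c1ccccc1)(c1ccccc1)C(C)(C)C)C(OC(C)=O)[C@@H](O[Si](C)(C)C(C)(C)C)[C@H](C(=C)CO[Si](C)(C)C(C)(C)C)[C@H](OCc1ccc(OC)c(OC)c1)[C@@H](OCc1ccc(OC)cc1)C(=O)C=C
F6 | step 10 | C6 epimer of 16 | CCOC(=O)[C@H](O)[C@H](C(=C)CO[Si](C)(C)C(C)(C)C)[C@H](OCc1ccc(OC)c(OC)c1)[C@@H](OCc1ccc(OC)cc1)[C@H](O[Si](CC)(CC)CC)C=C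
F7 | step 10 | 6-O-(4-nitrobenzoyl) derivative of 16 | CCOC(=O)[C@@H](OC(=O)c1ccc(cc1)[N+](=O)[O-])[C@H](C(=C)CO[Si](C)(C)C(C)(C)C)[C@H](OCc1ccc(OC)c(OC)c1)[C@@H](OCc1ccc(OC)cc1)[C@H](O[Si](CC)(CC)CC)C=C
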